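**Plan**

- Retrosynthetic cuts, in order: the chalcone Cα=Cβ bond (Claisen–Schmidt), the aryl–acetyl bond (ortho-lithiation), O1–C2 of the oxane (allyl cation etherification), the alkene of the open-chain heptenediol (cross-metathesis), the C4–aryl bond (Negishi coupling) and the C5–C6 bond (vinylogous aldol).
- Enabling feature: C2 of the oxane ring (O1, C2–C6) carries a 2-(4-hydroxyphenyl)ethyl chain, i.e. a hydrogenated styryl group. O1–C2 can therefore be made by letting the C6 oxygen trap a 1-(4-oxyphenyl)allyl cation at the carbon remote from the arene.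
- Forward order: a δ-lactone ring is built first as a stereochemical template, opened to an acyclic hydroxy alkene and extended to the heptenediol. The oxane ring then closes in the rhenium step; saturation, acetylation, chalcone condensation and deprotection follow.
- Stereochemistry: C6 comes from a Ti/(S)-BINOL vinylogous Mukaiyama aldol, C4 from copper hydride delivery anti to the C6 aryl group in the unsaturated lactone, and C2 from thermodynamic equilibration to the all-equatorial chair in the key step.
- All phenols travel as methoxymethyl (MOM) ethers and are released together in the last step.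

Key step: step 11

Remark: diene 2 and aldehyde 1 are taken as purchased; the silylated adduct 3 is drawn as the (Z)-enol silyl ether, its geometry being immaterial because both silyl groups are hydrolysed in the same flask; lactol 13 and the C7 carbinol of 15/16 are mixtures at the centre left undefined in their SMILES.

**Route**

Step 1
Reactants: 1 4-(methoxymethoxy)benzaldehyde; 2 1-methoxy-1,3-bis(trimethylsilyloxy)buta-1,3-diene
Product: 4 methyl (5S)-5-hydroxy-5-[4-(methoxymethoxy)phenyl]-3-oxopentanoate, via bis-silylated aldol adduct 3 (not isolated)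
Conditions: Ti(OiPr)4 (10 mol %), (S)-BINOL (10 mol %), 4 Å MS, THF, −78 °C to rt; then 1 M HCl, THF, 0 °C
Reagents that add atoms: none
Why: Catalytic asymmetric vinylogous Mukaiyama aldol reaction in which the titanium–BINOL complex activates the aldehyde and the diene adds through its terminal carbon; the (S)-ligand is chosen because this catalyst class delivers, from aromatic aldehydes, the carbinol with the same descriptor as the ligand, so Si-face attack should set the (S)-benzylic carbinol (later C6), and brief cold dilute acid removes both silyl groups without touching the aryl acetal.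

Step 2
Reactants: 4 methyl (5S)-5-hydroxy-5-[4-(methoxymethoxy)phenyl]-3-oxopentanoate
Product: 5 (6S)-6-[4-(methoxymethoxy)phenyl]oxane-2,4-dione
Conditions: K2CO3, MeOH, rt; then 1 M HCl to pH 3, 0 °C
Reagents that add atoms: none
Why: Base-mediated lactonisation of a δ-hydroxy-β-keto ester, driven by removal of the cyclic β-dicarbonyl as its enolate, which is released on cold acidification; the carbinol centre takes no part.

Step 3
Reactants: 5 (6S)-6-[4-(methoxymethoxy)phenyl]oxane-2,4-dione
Product: 6 (2S)-2-[4-(methoxymethoxy)phenyl]-6-oxo-3,6-dihydro-2H-pyran-4-yl trifluoromethanesulfonate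
Conditions: Tf2O, Et3N, CH2Cl2, −78 °C
Reagents that add atoms: trifluoromethanesulfonic anhydride, O=S(=O)(OS(=O)(=O)C(F)(F)F)C(F)(F)F
Why: O-Sulfonylation of the cyclic vinylogous acid at the C4 oxygen gives the enol triflate, the standard activation of 4-hydroxy-5,6-dihydropyranones for cross-coupling.

Step 4
Reactants: 7 5-methoxyresorcinol
Product: 8 1-methoxy-3,5-bis(methoxymethoxy)benzene
Conditions: MOMCl, i-Pr2NEt, CH2Cl2, 0 °C to rt
Reagents that add atoms: chloromethyl methyl ether, COCCl
Why: Williamson-type acetalisation of both phenols; the MOM groups later direct both metalations and mask the phenols to the end.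

Step 5
Reactants: 8 1-methoxy-3,5-bis(methoxymethoxy)benzene; 6 (2S)-2-[4-(methoxymethoxy)phenyl]-6-oxo-3,6-dihydro-2H-pyran-4-yl trifluoromethanesulfonate
Product: 11 (6S)-4-[4-methoxy-2,6-bis(methoxymethoxy)phenyl]-6-[4-(methoxymethoxy)phenyl]-5,6-dihydro-2H-pyran-2-one, via aryllithium 9 (not isolated), via arylzinc chloride 10 (not isolated)
Conditions: n-BuLi, THF, 0 °C; ZnCl2, THF, 0 °C to rt; then 6, Pd2(dba)3 (2.5 mol %), SPhos (10 mol %), THF, rt to 45 °C
Reagents that add atoms: none
Why: Directed ortho-metalation at the C–H flanked by two chelating OMOM groups (kinetically the most acidic site), transmetalation to zinc and Negishi coupling with the vinylogous acyl triflate; the arylzinc tolerates the lactone, is not lost by protodemetalation as a 2,6-dialkoxyarylboronic acid would be, and SPhos-type ligands are known to carry di-ortho-substituted aryl partners.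

Step 6
Reactants: 11 (6S)-4-[4-methoxy-2,6-bis(methoxymethoxy)phenyl]-6-[4-(methoxymethoxy)phenyl]-5,6-dihydro-2H-pyran-2-one
Product: 12 (4S,6S)-4-[4-methoxy-2,6-bis(methoxymethoxy)phenyl]-6-[4-(methoxymethoxy)phenyl]oxan-2-one (4,6-cis)
Conditions: Cu(OAc)2·H2O (5 mol %), 1,2-bis(diphenylphosphino)benzene (5 mol %), (EtO)2MeSiH, t-BuOH, toluene, rt
Reagents that add atoms: none
Why: Copper hydride conjugate reduction of a β-aryl unsaturated δ-lactone, in which hydride should reach C4 of the half-chair on the face opposite the pseudo-equatorial C6 aryl group (the usual trans addition to 6-substituted dihydropyranones), so that the C4 aryl ends up cis to the C6 aryl; the benzylic lactone C–O bond, which hydrogenation over palladium would endanger, is not touched.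

Step 7
Reactants: 12 (4S,6S)-4-[4-methoxy-2,6-bis(methoxymethoxy)phenyl]-6-[4-(methoxymethoxy)phenyl]oxan-2-one
Product: 13 (4S,6S)-4-[4-methoxy-2,6-bis(methoxymethoxy)phenyl]-6-[4-(methoxymethoxy)phenyl]oxan-2-ol (anomer mixture)
Conditions: DIBAL-H, CH2Cl2, −78 °C; Rochelle salt work-up
Reagents that add atoms: none
Why: Partial reduction of a δ-lactone stops at the stable tetrahedral aluminium acetal at −78 °C and gives the lactol on work-up.

Step 8
Reactants: 13 (4S,6S)-4-[4-methoxy-2,6-bis(methoxymethoxy)phenyl]-6-[4-(methoxymethoxy)phenyl]oxan-2-ol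
Product: 14 (1S,3R)-3-[4-methoxy-2,6-bis(methoxymethoxy)phenyl]-1-[4-(methoxymethoxy)phenyl]hex-5-en-1-ol
Conditions: Ph3PCH3Br, KOt-Bu (3 equiv each), THF, 0 °C to rt
Reagents that add atoms: methyltriphenylphosphonium bromide, C[P+](c1ccccc1)(c1ccccc1)c1ccccc1.[Br-]
Why: Wittig methylenation of the hydroxy aldehyde in equilibrium with the lactol, a standard lactol opening; C4 is β to the aldehyde and cannot epimerise.

Step 9
Reactants: 1 4-(methoxymethoxy)benzaldehyde
Product: 15 1-[4-(methoxymethoxy)phenyl]prop-2-en-1-ol (racemic)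
Conditions: vinylmagnesium bromide, THF, 0 °C
Reagents that add atoms: vinylmagnesium bromide, C=C[Mg]Br
Why: Grignard 1,2-addition to an aromatic aldehyde; the carbinol is made racemic on purpose because its configuration is erased in step 11.

Step 10
Reactants: 14 (1S,3R)-3-[4-methoxy-2,6-bis(methoxymethoxy)phenyl]-1-[4-(methoxymethoxy)phenyl]hex-5-en-1-ol; 15 1-[4-(methoxymethoxy)phenyl]prop-2-en-1-ol
Product: 16 (1S,3R,5E)-3-[4-methoxy-2,6-bis(methoxymethoxy)phenyl]-1,7-bis[4-(methoxymethoxy)phenyl]hept-5-ene-1,7-diol (both C7 epimers)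
Conditions: Hoveyda–Grubbs II (5 mol %), 15 (3 equiv), 1,4-benzoquinone (10 mol %), CH2Cl2, 40 °C
Reagents that add atoms: none
Why: Olefin cross-metathesis between a reactive terminal alkene and a slowly dimerising secondary allylic alcohol used in excess, with a phosphine-free ruthenium carbene that tolerates free hydroxyl groups and should give the E-alkene; benzoquinone suppresses hydride-mediated isomerisation of the allylic alcohol.

Step 11
Reactants: 16 (1S,3R,5E)-3-[4-methoxy-2,6-bis(methoxymethoxy)phenyl]-1,7-bis[4-(methoxymethoxy)phenyl]hept-5-ene-1,7-diol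
Product: 17 (2R,4R,6S)-4-[4-methoxy-2,6-bis(methoxymethoxy)phenyl]-6-[4-(methoxymethoxy)phenyl]-2-{(E)-2-[4-(methoxymethoxy)phenyl]ethenyl}oxane (all-cis)
Conditions: Re2O7 (5 mol %), CH2Cl2 (0.02 M), 0 °C to rt
Reagents that add atoms: none
Why: Re2O7 converts either epimer of the benzylic and allylic C7 alcohol into a perrhenate ester that ionises to a 1-(4-alkoxyphenyl)allyl cation (equivalently, undergoes 1,3-transposition), and the C1 hydroxyl captures it at the terminus remote from the arene, forming O1–C2 of the oxane and restoring the conjugated (E)-styrene. The closest known reaction type is the rhenium(VII) oxide catalysed allylic alcohol transposition with intramolecular hydroxyl trapping that gives 2,6-cis-tetrahydropyrans. The ring closes in a 6-exo mode with respect to the allyl unit through a chair in which the C4 and C6 aryl groups, fixed in steps 6 and 1, are equatorial. The new stereocentre C2 is set under thermodynamic control: the allylic C2–O bond re-ionises under the conditions, so any 2,6-trans isomer reverts and the all-equatorial 2,4,6-cis chair should accumulate, which is why the carbinol epimer mixture can be used; if the benzylic C6–O bond also ionises it can only re-close to the same isomer because C4 is not epimerisable. The step needs capture by the free hydroxyl in preference to ether oxygens or arene carbons and needs the aryl acetals to survive; the first is secured by the six-membered chair transition state and dilution, the second by low catalyst loading at or below room temperature.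

Step 12
Reactants: 17 (2R,4R,6S)-4-[4-methoxy-2,6-bis(methoxymethoxy)phenyl]-6-[4-(methoxymethoxy)phenyl]-2-{(E)-2-[4-(methoxymethoxy)phenyl]ethenyl}oxane
Product: 18 (2S,4R,6S)-4-[4-methoxy-2,6-bis(methoxymethoxy)phenyl]-6-[4-(methoxymethoxy)phenyl]-2-{2-[4-(methoxymethoxy)phenyl]ethyl}oxane
Conditions: H2 (1 atm), 5% Pd/C, pyridine (0.5 equiv), EtOAc, rt
Reagents that add atoms: none
Why: Heterogeneous hydrogenation of the disubstituted styrene under neutral, amine-moderated conditions should be much faster than hydrogenolysis of the ring C–O bonds and leaves the acetals alone; saturation also removes the allylic activation of C2–O, so C2 can no longer epimerise (the descriptor changes from R to S only through priority).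

Step 13
Reactants: 18 (2S,4R,6S)-4-[4-methoxy-2,6-bis(methoxymethoxy)phenyl]-6-[4-(methoxymethoxy)phenyl]-2-{2-[4-(methoxymethoxy)phenyl]ethyl}oxane
Product: 20 1-[6-methoxy-2,4-bis(methoxymethoxy)-3-{(2S,4R,6S)-2-[4-(methoxymethoxy)phenyl]-6-{2-[4-(methoxymethoxy)phenyl]ethyl}oxan-4-yl}phenyl]ethan-1-one, via aryllithium 19 (not isolated)
Conditions: n-BuLi (1.2 equiv), THF, −20 to 0 °C; then MeC(O)N(OMe)Me, −78 °C to rt; aq. NH4Cl
Reagents that add atoms: N-methoxy-N-methylacetamide, CC(=O)N(C)OC
Why: Directed ortho-metalation, in which only the C–H bonds of the phloroglucinol ring lie between two oxygen substituents (OMOM and OMe) and should be deprotonated fastest, followed by single acylation through the chelated Weinreb adduct; the two flanked positions are equivalent by rotation about the C4–aryl bond.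

Step 14
Reactants: 20 the acetophenone from step 13; 1 4-(methoxymethoxy)benzaldehyde
Product: 21 (2E)-1-[6-methoxy-2,4-bis(methoxymethoxy)-3-{(2S,4R,6S)-2-[4-(methoxymethoxy)phenyl]-6-{2-[4-(methoxymethoxy)phenyl]ethyl}oxan-4-yl}phenyl]-3-[4-(methoxymethoxy)phenyl]prop-2-en-1-one
Conditions: KOH, EtOH, rt
Reagents that add atoms: none
Why: Claisen–Schmidt condensation of the methyl ketone enolate with a non-enolisable aldehyde, with E1cB dehydration to the favoured (E)-chalcone; all phenols are masked, so no phenoxide deactivates the ketone.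

Step 15
Reactants: 21 the penta-MOM chalcone from step 14
Product: 22 (2E)-1-[2,4-dihydroxy-3-{(2S,4R,6S)-2-(4-hydroxyphenyl)-6-[2-(4-hydroxyphenyl)ethyl]oxan-4-yl}-6-methoxyphenyl]-3-(4-hydroxyphenyl)prop-2-en-1-one
Conditions: 3 M HCl (aq.), MeOH, rt to 40 °C
Reagents that add atoms: none
Why: Acid-catalysed acetal exchange to methanol removes all five MOM groups while the aryl methyl ether stays, and mild conditions of the kind used for 2'-hydroxy-6'-methoxychalcones should keep the hydrogen-bonded chalcone from closing to the flavanone and the benzylic ring C–O bond from ionising.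

**Compound list**

1 | 4-(methoxymethoxy)benzaldehyde | O=Cc1ccc(OCOC)cc1 | starting material
2 | 1-methoxy-1,3-bis(trimethylsilyloxy)buta-1,3-diene | COC(O[Si](C)(C)C)=CC(=C)O[Si](C)(C)C | starting material
3 | methyl (2Z,5S)-5-[4-(methoxymethoxy)phenyl]-3,5-bis(trimethylsilyloxy)pent-2-enoate | COC(=O)/C=C(/C[C@H](O[Si](C)(C)C)c1ccc(OCOC)cc1)O[Si](C)(C)C | intermediate (not isolated)
4 | methyl (5S)-5-hydroxy-5-[4-(methoxymethoxy)phenyl]-3-oxopentanoate | COC(=O)CC(=O)C[C@H](O)c1ccc(OCOC)cc1 | intermediate
5 | (6S)-6-[4-(methoxymethoxy)phenyl]oxane-2,4-dione | O=C1CC(=O)C[C@@H](c2ccc(OCOC)cc2)O1 | intermediate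
6 | (2S)-2-[4-(methoxymethoxy)phenyl]-6-oxo-3,6-dihydro-2H-pyran-4-yl trifluoromethanesulfonate | O=C1C=C(OS(=O)(=O)C(F)(F)F)C[C@@H](c2ccc(OCOC)cc2)O1 | intermediate
7 | 5-methoxyresorcinol | COc1cc(O)cc(O)c1 | starting material
8 | 1-methoxy-3,5-bis(methoxymethoxy)benzene | COCOc1cc(OC)cc(OCOC)c1 | intermediate
9 | [4-methoxy-2,6-bis(methoxymethoxy)phenyl]lithium | [Li]c1c(OCOC)cc(OC)cc1OCOC | intermediate (not isolated)
10 | chlorido[4-methoxy-2,6-bis(methoxymethoxy)phenyl]zinc | Cl[Zn]c1c(OCOC)cc(OC)cc1OCOC | intermediate (not isolated)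
11 | (6S)-4-[4-methoxy-2,6-bis(methoxymethoxy)phenyl]-6-[4-(methoxymethoxy)phenyl]-5,6-dihydro-2H-pyran-2-one | O=C1C=C(c2c(OCOC)cc(OC)cc2OCOC)C[C@@H](c2ccc(OCOC)cc2)O1 | intermediate
12 | (4S,6S)-4-[4-methoxy-2,6-bis(methoxymethoxy)phenyl]-6-[4-(methoxymethoxy)phenyl]oxan-2-one | O=C1C[C@@H](c2c(OCOC)cc(OC)cc2OCOC)C[C@@H](c2ccc(OCOC)cc2)O1 | intermediate
13 | (4S,6S)-4-[4-methoxy-2,6-bis(methoxymethoxy)phenyl]-6-[4-(methoxymethoxy)phenyl]oxan-2-ol, anomer mixture | OC1C[C@@H](c2c(OCOC)cc(OC)cc2OCOC)C[C@@H](c2ccc(OCOC)cc2)O1 | intermediate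
14 | (1S,3R)-3-[4-methoxy-2,6-bis(methoxymethoxy)phenyl]-1-[4-(methoxymethoxy)phenyl]hex-5-en-1-ol | O[C@H](c1ccc(OCOC)cc1)C[C@H](c1c(OCOC)cc(OC)cc1OCOC)CC=C | intermediate
15 | 1-[4-(methoxymethoxy)phenyl]prop-2-en-1-ol, racemic | C=CC(O)c1ccc(OCOC)cc1 | intermediate
16 | (1S,3R,5E)-3-[4-methoxy-2,6-bis(methoxymethoxy)phenyl]-1,7-bis[4-(methoxymethoxy)phenyl]hept-5-ene-1,7-diol, C7 epimers | O[C@H](c1ccc(OCOC)cc1)C[C@H](c1c(OCOC)cc(OC)cc1OCOC)C/C=C/C(O)c1ccc(OCOC)cc1 | intermediate
17 | (2R,4R,6S)-4-[4-methoxy-2,6-bis(methoxymethoxy)phenyl]-6-[4-(methoxymethoxy)phenyl]-2-{(E)-2-[4-(methoxymethoxy)phenyl]ethenyl}oxane | COCOc1cc(OC)cc(OCOC)c1[C@@H]2C[C@H](/C=C/c3ccc(OCOC)cc3)O[C@H](c3ccc(OCOC)cc3)C2 | intermediate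
18 | (2S,4R,6S)-4-[4-methoxy-2,6-bis(methoxymethoxy)phenyl]-6-[4-(methoxymethoxy)phenyl]-2-{2-[4-(methoxymethoxy)phenyl]ethyl}oxane | COCOc1cc(OC)cc(OCOC)c1[C@@H]2C[C@H](CCc3ccc(OCOC)cc3)O[C@H](c3ccc(OCOC)cc3)C2 | intermediate
19 | aryllithium of 18, lithiated on the phloroglucinol ring between OMe and OMOM | COCOc1cc(OC)c([Li])c(OCOC)c1[C@@H]2C[C@H](CCc3ccc(OCOC)cc3)O[C@H](c3ccc(OCOC)cc3)C2 | intermediate (not isolated)
20 | 1-[6-methoxy-2,4-bis(methoxymethoxy)-3-{(2S,4R,6S)-2-[4-(methoxymethoxy)phenyl]-6-{2-[4-(methoxymethoxy)phenyl]ethyl}oxan-4-yl}phenyl]ethan-1-one | COCOc1cc(OC)c(C(C)=O)c(OCOC)c1[C@@H]2C[C@H](CCc3ccc(OCOC)cc3)O[C@H](c3ccc(OCOC)cc3)C2 | intermediate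
21 | (2E)-1-[6-methoxy-2,4-bis(methoxymethoxy)-3-{(2S,4R,6S)-2-[4-(methoxymethoxy)phenyl]-6-{2-[4-(methoxymethoxy)phenyl]ethyl}oxan-4-yl}phenyl]-3-[4-(methoxymethoxy)phenyl]prop-2-en-1-one | COCOc1cc(OC)c(C(=O)/C=C/c3ccc(OCOC)cc3)c(OCOC)c1[C@@H]2C[C@H](CCc3ccc(OCOC)cc3)O[C@H](c3ccc(OCOC)cc3)C2 | intermediate
22 | (2E)-1-[2,4-dihydroxy-3-{(2S,4R,6S)-2-(4-hydroxyphenyl)-6-[2-(4-hydroxyphenyl)ethyl]oxan-4-yl}-6-methoxyphenyl]-3-(4-hydroxyphenyl)prop-2-en-1-one | COc1cc(O)c([C@@H]2C[C@H](CCc3ccc(O)cc3)O[C@H](c3ccc(O)cc3)C2)c(O)c1C(=O)/C=C/c1ccc(O)cc1 | target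

**Step count**

Total: 15 steps. Longest linear sequence: 13 steps (1, 2, 3, 5, 6, 7, 8, 10, 11, 12, 13, 14, 15); steps 4 and 9 are side branches.

**Steps most likely to fail, with fallbacks**

Step 13. Metalation may occur at the wrong site (ortho to the acetal ethers on the two 4-oxyphenyl rings, or at the benzylic C6–H), and the hindered aryllithium may enolise the Weinreb amide instead of adding to it. The fallback replaces kinetic acidity by electrophilic substitution as the source of site selectivity. It sets out from 18: one equivalent of NBS in MeCN at 0 °C should brominate only the trioxygenated ring and give (2S,4R,6S)-4-[3-bromo-4-methoxy-2,6-bis(methoxymethoxy)phenyl]-6-[4-(methoxymethoxy)phenyl]-2-{2-[4-(methoxymethoxy)phenyl]ethyl}oxane F1. Bromine–lithium exchange with n-BuLi at −78 °C is faster than any deprotonation; trapping with N-methoxy-N-methylacetamide (or with acetaldehyde followed by Dess–Martin oxidation if enolisation persists) returns to the route at 20.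

Step 11. Perrhenic acid formed in the flask may strip methoxymethyl groups, the allyl cation may be captured by an ortho ether oxygen or by an electron-rich arene of a second molecule, and the benzylic carbinol may eliminate before ring closure. The fallback makes the same O1–C2 bond by oxa-Michael addition and sets out from lactol 13.
- Heating 13 with ethyl (triphenylphosphoranylidene)acetate in toluene, then catalytic DBU to complete and equilibrate the conjugate addition, should give the 2,6-cis ester ethyl 2-[(2R,4R,6S)-4-[4-methoxy-2,6-bis(methoxymethoxy)phenyl]-6-[4-(methoxymethoxy)phenyl]oxan-2-yl]acetate F2.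
- DIBAL-H at −78 °C gives 2-[(2R,4R,6S)-4-[4-methoxy-2,6-bis(methoxymethoxy)phenyl]-6-[4-(methoxymethoxy)phenyl]oxan-2-yl]acetaldehyde F3.
- 4-(Methoxymethoxy)phenylmagnesium bromide gives the benzylic alcohol 2-[(2R,4R,6S)-4-[4-methoxy-2,6-bis(methoxymethoxy)phenyl]-6-[4-(methoxymethoxy)phenyl]oxan-2-yl]-1-[4-(methoxymethoxy)phenyl]ethan-1-ol F4 as an epimer mixture.
- Dehydration with the Burgess reagent gives the conjugated (E)-styrene, returning to the route at 17.

Step 10. Ruthenium hydrides may isomerise the electron-rich aryl vinyl carbinol to the ethyl ketone, the carbinol may homodimerise, and conversion of the hindered diol-forming pair may stall. The fallback builds the allylic alcohol by acetylide addition and trans-reduction and sets out from lactol 13.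
- Ohira–Bestmann homologation (dimethyl 1-diazo-2-oxopropylphosphonate, K2CO3, MeOH) gives (1S,3R)-3-[4-methoxy-2,6-bis(methoxymethoxy)phenyl]-1-[4-(methoxymethoxy)phenyl]hex-5-yn-1-ol F5.
- Double deprotonation with n-BuLi and addition to aldehyde 1 gives (1S,3R)-3-[4-methoxy-2,6-bis(methoxymethoxy)phenyl]-1,7-bis[4-(methoxymethoxy)phenyl]hept-5-yne-1,7-diol F6.
- Red-Al reduction, directed by the propargylic alkoxide, gives the (E)-allylic alcohol, returning to the route at 16.

**Further compounds**

F1 | step 13 | (2S,4R,6S)-4-[3-bromo-4-methoxy-2,6-bis(methoxymethoxy)phenyl]-6-[4-(methoxymethoxy)phenyl]-2-{2-[4-(methoxymethoxy)phenyl]ethyl}oxane | COCOc1cc(OC)c(Br)c(OCOC)c1[C@@H]2C[C@H](CCc3ccc(OCOC)cc3)O[C@H](c3ccc(OCOC)cc3)C2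
F2 | step 11 | ethyl 2-[(2R,4R,6S)-4-[4-methoxy-2,6-bis(methoxymethoxy)phenyl]-6-[4-(methoxymethoxy)phenyl]oxan-2-yl]acetate | COCOc1cc(OC)cc(OCOC)c1[C@@H]2C[C@H](CC(=O)OCC)O[C@H](c3ccc(OCOC)cc3)C2
F3 | step 11 | 2-[(2R,4R,6S)-4-[4-methoxy-2,6-bis(methoxymethoxy)phenyl]-6-[4-(methoxymethoxy)phenyl]oxan-2-yl]acetaldehyde | COCOc1cc(OC)cc(OCOC)c1[C@@H]2C[C@H](CC=O)O[C@H](c3ccc(OCOC)cc3)C2
F4 | step 11 | 2-[(2R,4R,6S)-4-[4-methoxy-2,6-bis(methoxymethoxy)phenyl]-6-[4-(methoxymethoxy)phenyl]oxan-2-yl]-1-[4-(methoxymethoxy)phenyl]ethan-1-ol, carbinol epimers | COCOc1cc(OC)cc(OCOC)c1[C@@H]2C[C@H](CC(O)c3ccc(OCOC)cc3)O[C@H](c3ccc(OCOC)cc3)C2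
F5 | step 10 | (1S,3R)-3-[4-methoxy-2,6-bis(methoxymethoxy)phenyl]-1-[4-(methoxymethoxy)phenyl]hex-5-yn-1-ol | O[C@H](c1ccc(OCOC)cc1)C[C@H](c1c(OCOC)cc(OC)cc1OCOC)CC#C
F6 | step 10 | (1S,3R)-3-[4-methoxy-2,6-bis(methoxymethoxy)phenyl]-1,7-bis[4-(methoxymethoxy)phenyl]hept-5-yne-1,7-diol, C7 epimers | O[C@H](c1ccc(OCOC)cc1)C[C@H](c1c(OCOC)cc(OC)cc1OCOC)CC#CC(O)c1ccc(OCOC)cc1
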